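**Retrosynthetic overview**
1. Side chain last: the C-12/C-13 bond comes from Negishi coupling of a C-12 alkylzinc on the finished core with an (E)-enol tosylate, which fixes the (13Z)-acetoxy enoate; the tert-butyl ester is cleaved at the end.
2. Ring A is cut at C-3/C-4 and C-1/C-10: a [3+3] annulation of (E)-1,3-bis(trimethylsilyl)propene (a propane-1,3-diyl dianion equivalent) onto a ring B enone.
3. Enabling feature: C-5, the α-carbon of the C-6 ketone in ring B, carries both C-4 (gem-dimethyl) and C-10 (methyl), so C-4/C-5/C-10 is a 2-acylallyl unit that is electrophilic at both ends (cation at C-4, enone β-carbon at C-10).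
4. Ring order: ring B first (organocatalytic Michael/aldol sets C-9), ring A second (C-9 directs C-10, C-5 equilibrates to trans), then the C-7/C-8 methyl enone.

Key step: step 7

Assumption: locants follow labdane numbering (ring A = C-1 to C-5 and C-10, ring B = C-5 to C-10, side chain C-11 to C-16), and the (S)-prolinol silyl ether is taken to shield the enamine face that leads to (S)-3, as in related aldehyde Michael additions.

**Step 1**
Reactants: 1 4-chlorobutanal; 2 but-3-en-2-one
Product: 3 (S)-2-(2-chloroethyl)-5-oxohexanal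
Conditions: (S)-α,α-diphenylprolinol trimethylsilyl ether (5 mol%), ethyl 3,4-dihydroxybenzoate (20 mol%), neat, 4 °C
Reagents that add atoms: none
Why: Enamine-catalysed asymmetric Michael addition of an unbranched aldehyde to a vinyl ketone, in which the diphenyl(silyloxy)methyl group shields one face of the E-enamine so that the C-9 stereocentre should form with the (S) configuration.

**Step 2**
Reactants: 3 (S)-2-(2-chloroethyl)-5-oxohexanal
Product: 5 (S)-4-(2-chloroethyl)cyclohex-2-en-1-one, via β-hydroxy ketone 4 (not isolated)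
Conditions: p-TsOH·H2O (20 mol%), toluene, 60 °C
Reagents that add atoms: none
Why: Acid-catalysed intramolecular aldol condensation (Robinson-type cyclodehydration) in which the methyl ketone enol adds to the aldehyde and water is lost towards the ketone; acid avoids enolate alkylation by the chloride, and ring closure should outrun enolisation at C-9.

**Step 3**
Reactants: 5 (S)-4-(2-chloroethyl)cyclohex-2-en-1-one
Product: 7 (S)-4-(2-chloroethyl)-3-methylcyclohex-2-en-1-one, via silyl enol ether 6 (not isolated)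
Conditions: MeMgBr, CuBr·SMe2 (10 mol%), Me3SiCl, THF, −78 °C; then Pd(OAc)2 (10 mol%), O2 (1 atm), DMSO, 25 °C
Reagents that add atoms: methylmagnesium bromide C[Mg]Br
Why: Copper-catalysed conjugate methylation trapped as the regiodefined silyl enol ether (methyl anti to the C-9 chain, a centre that is erased again), then Saegusa–Ito dehydrogenation, which can only eliminate towards the C-10 hydrogen and so returns the enone with the C-10 methyl in place.

**Step 4**
Reactants: 7 (S)-4-(2-chloroethyl)-3-methylcyclohex-2-en-1-one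
Product: 9 (S)-2-bromo-4-(2-chloroethyl)-3-methylcyclohex-2-en-1-one, via dibromide 8 (not isolated)
Conditions: Br2, CH2Cl2, 0 °C; then Et3N, 0 → 25 °C
Reagents that add atoms: bromine BrBr
Why: Bromine addition to the enone followed by amine-induced dehydrobromination through the acidic α-hydrogen is the standard route to α-bromo enones; no stereocentre is formed or touched.

**Step 5**
Reactants: 9 (S)-2-bromo-4-(2-chloroethyl)-3-methylcyclohex-2-en-1-one; 10 4,4,5,5-tetramethyl-2-(prop-1-en-2-yl)-1,3,2-dioxaborolane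
Product: 11 (S)-4-(2-chloroethyl)-3-methyl-2-(prop-1-en-2-yl)cyclohex-2-en-1-one
Conditions: PdCl2(dppf) (5 mol%), K3PO4, 1,4-dioxane/H2O, 80 °C
Reagents that add atoms: none
Why: Suzuki–Miyaura coupling of an α-bromo enone (an activated vinyl bromide) with an alkenylboronate places C-4 on C-5 as a cross-conjugated isopropenyl group; no stereocentre is formed.

**Step 6**
Reactants: 12 allyltrimethylsilane
Product: 14 (E)-1,3-bis(trimethylsilyl)prop-1-ene, via silylallyllithium 13 (not isolated)
Conditions: s-BuLi, TMEDA, THF, −78 °C; then Me3SiCl, −78 → 0 °C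
Reagents that add atoms: chlorotrimethylsilane C[Si](C)(C)Cl
Why: Deprotonation of the allylsilane gives the 1-silylallyl anion, which is silylated at the less hindered γ-terminus to give the (E)-1,3-disilylpropene (allyl anion silylation).

**Step 7**
Reactants: 11 (S)-4-(2-chloroethyl)-3-methyl-2-(prop-1-en-2-yl)cyclohex-2-en-1-one; 14 (E)-1,3-bis(trimethylsilyl)prop-1-ene
Product: 17 (4S,4aS,8aR)-4-(2-chloroethyl)-4a,8,8-trimethyl-3,4,4a,5,8,8a-hexahydronaphthalen-1(2H)-one, via tertiary chloride 15 (not isolated), via allylsilane enone 16 (not isolated)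
Conditions: dry HCl (1.05 equiv), CH2Cl2, −20 °C, then N2 purge; 14, TiCl4, CH2Cl2, −78 → −30 °C; aq. NaHCO3; then p-TsOH (cat.), CH2Cl2, 25 °C
Reagents that add atoms: none
Why: Proposed new method: TiCl4 ionises the tertiary allylic chloride 15 to the 2-acylallyl cation delocalised over C-4 and C-10; the silyl-bearing vinyl carbon of 14 attacks the open gem-dimethyl terminus (C-3/C-4 bond, anti SE2' with loss of Me3SiCl), and the α-silyl allylsilane 16 so formed adds through its CH2 terminus to the TiCl4-activated enone at C-10 (C-1/C-10 bond), the β-silyl cation at C-2 collapsing to the C-2/C-3 alkene. The closest known reaction types are the TiCl4 allylation of tert-alkyl chlorides with allylsilanes and the intramolecular Hosomi–Sakurai (enone-initiated, allylsilane-terminated cation–olefin) cyclisation; new is their union in one flask, with a 1,3-disilylpropene acting as a propane-1,3-diyl dianion equivalent towards a 2-acylallyl dication equivalent. Ring A closes in a chair-like 6-endo-trig mode onto the enone β-carbon, the same 1,5-diene topology as a polyene cyclisation. The C-10 quaternary centre is set by the C-9 stereocentre, whose 2-chloroethyl group is pseudoaxial (A1,2 strain with the C-10 methyl) and blocks one face, so C-1 enters anti and methyl and side chain end cis; C-5 is set by protonation of the titanium enolate and acid equilibration to the trans ring fusion. The step needs carbon–carbon bond formation at C-4 to outrun proton loss from the cation and 1,2-addition to the ketone, which the high nucleophilicity of the allylsilane, the low temperature and the hindered, tetrasubstituted carbonyl should secure.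

**Step 8**
Reactants: 17 (4S,4aS,8aR)-4-(2-chloroethyl)-4a,8,8-trimethyl-3,4,4a,5,8,8a-hexahydronaphthalen-1(2H)-one
Product: 18 (4S,4aS,8aR)-4-(2-chloroethyl)-4a,8,8-trimethyloctahydronaphthalen-1(2H)-one
Conditions: H2 (1 atm), Pd/C, EtOAc, 25 °C
Reagents that add atoms: none
Why: Catalytic hydrogenation of the cis-disubstituted ring A alkene under neutral conditions, which leave the ketone and the primary chloride alone; no stereocentre is made.

**Step 9**
Reactants: 18 (4S,4aS,8aR)-4-(2-chloroethyl)-4a,8,8-trimethyloctahydronaphthalen-1(2H)-one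
Product: 19 (4R,4aS,8aR)-4-(2-chloroethyl)-4a,8,8-trimethyl-4a,5,6,7,8,8a-hexahydronaphthalen-1(4H)-one
Conditions: IBX, toluene/DMSO, 70 °C
Reagents that add atoms: none
Why: IBX dehydrogenation of a ketone to its enone, which can only run towards C-7/C-8 and cannot over-oxidise because C-4 and C-10 are quaternary.

**Step 10**
Reactants: 19 (4R,4aS,8aR)-4-(2-chloroethyl)-4a,8,8-trimethyl-4a,5,6,7,8,8a-hexahydronaphthalen-1(4H)-one
Product: 21 (4R,4aS,8aR)-4-(2-chloroethyl)-3,4a,8,8-tetramethyl-4a,5,6,7,8,8a-hexahydronaphthalen-1(4H)-one, via silyl enol ether 20 (not isolated)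
Conditions: MeMgBr, CuBr·SMe2 (10 mol%), Me3SiCl, THF, −78 °C; then Pd(OAc)2 (10 mol%), O2 (1 atm), DMSO, 25 °C
Reagents that add atoms: methylmagnesium bromide C[Mg]Br
Why: The same conjugate methylation and Saegusa–Ito dehydrogenation as in step 3 now places the C-8 methyl; the transient C-8 centre (methyl anti to the C-9 chain and the C-10 methyl) is flattened when the C-7/C-8 alkene re-forms.

**Step 11**
Reactants: 21 (4R,4aS,8aR)-4-(2-chloroethyl)-3,4a,8,8-tetramethyl-4a,5,6,7,8,8a-hexahydronaphthalen-1(4H)-one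
Product: 22 (4R,4aS,8aR)-4-(2-iodoethyl)-3,4a,8,8-tetramethyl-4a,5,6,7,8,8a-hexahydronaphthalen-1(4H)-one
Conditions: NaI, acetone, reflux
Reagents that add atoms: sodium iodide [Na+].[I-]
Why: Finkelstein halide exchange at the unhindered primary chloride, driven by precipitation of NaCl.

**Step 12**
Reactants: 23 tert-butyl 4-chloro-3-oxobutanoate
Product: 24 tert-butyl 4-acetoxy-3-oxobutanoate
Conditions: KOAc, AcOH, 60 °C
Reagents that add atoms: potassium acetate CC(=O)[O-].[K+]
Why: SN2 displacement of the activated α-chloro ketone by acetate in a buffered medium that keeps the β-keto ester from self-condensing.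

**Step 13**
Reactants: 24 tert-butyl 4-acetoxy-3-oxobutanoate
Product: 25 tert-butyl (2E)-4-acetoxy-3-(tosyloxy)but-2-enoate
Conditions: TsCl, N-methylimidazole, Et3N, MeCN, −10 → 25 °C
Reagents that add atoms: 4-toluenesulfonyl chloride Cc1ccc(cc1)S(Cl)(=O)=O
Why: Enol sulfonylation of a β-keto ester under non-chelating amine conditions, which is known to give the (E)-enol tosylate (tosyloxy trans to the ester) and so fixes the acetoxymethyl group cis to the ester.

**Step 14**
Reactants: 22 (4R,4aS,8aR)-4-(2-iodoethyl)-3,4a,8,8-tetramethyl-4a,5,6,7,8,8a-hexahydronaphthalen-1(4H)-one; 25 tert-butyl (2E)-4-acetoxy-3-(tosyloxy)but-2-enoate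
Product: 27 tert-butyl (2Z)-4-acetoxy-3-{2-[(1R,4aR,8aS)-2,5,5,8a-tetramethyl-4-oxo-1,4,4a,5,6,7,8,8a-octahydronaphthalen-1-yl]ethyl}but-2-enoate, via alkylzinc iodide 26 (not isolated)
Conditions: Zn dust, LiCl, THF, 30 °C; then 25, PdCl2(dppf) (5 mol%), THF, 25–40 °C
Reagents that add atoms: none
Why: Zinc insertion into the primary iodide tolerates the enone, and Negishi coupling of the alkylzinc with the β-tosyloxy enoate proceeds with retention of alkene geometry, so the chain ends trans and the acetoxymethyl group cis to the ester.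

**Step 15**
Reactants: 27 tert-butyl (2Z)-4-acetoxy-3-{2-[(1R,4aR,8aS)-2,5,5,8a-tetramethyl-4-oxo-1,4,4a,5,6,7,8,8a-octahydronaphthalen-1-yl]ethyl}but-2-enoate
Product: 28 (2Z)-4-acetoxy-3-{2-[(1R,4aR,8aS)-2,5,5,8a-tetramethyl-4-oxo-1,4,4a,5,6,7,8,8a-octahydronaphthalen-1-yl]ethyl}but-2-enoic acid
Conditions: CF3CO2H, CH2Cl2, 0 → 25 °C
Reagents that add atoms: none
Why: Acidolysis of the tert-butyl ester (loss of isobutene) frees the acid without touching the primary acetate, the enone or the alkene geometry; base is avoided because a free C-16 hydroxyl cis to the carboxyl would lactonise.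

**Compound list**
1 | 4-chlorobutanal | O=CCCCCl | starting material
2 | but-3-en-2-one | CC(=O)C=C | starting material
3 | (S)-2-(2-chloroethyl)-5-oxohexanal | ClCC[C@@H](C=O)CCC(C)=O | intermediate
4 | (4S)-4-(2-chloroethyl)-3-hydroxycyclohexan-1-one (carbinol centre undefined) | ClCC[C@@H]1CCC(=O)CC1O | intermediate
5 | (S)-4-(2-chloroethyl)cyclohex-2-en-1-one | ClCC[C@@H]1CCC(=O)C=C1 | intermediate
6 | {[(3S,4S)-4-(2-chloroethyl)-3-methylcyclohex-1-en-1-yl]oxy}trimethylsilane | ClCC[C@@H]1CCC(O[Si](C)(C)C)=C[C@H]1C | intermediate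
7 | (S)-4-(2-chloroethyl)-3-methylcyclohex-2-en-1-one | ClCC[C@@H]1CCC(=O)C=C1C | intermediate
8 | (4S)-2,3-dibromo-4-(2-chloroethyl)-3-methylcyclohexan-1-one (bromine-bearing centres undefined) | ClCC[C@@H]1CCC(=O)C(Br)C1(C)Br | intermediate
9 | (S)-2-bromo-4-(2-chloroethyl)-3-methylcyclohex-2-en-1-one | ClCC[C@@H]1CCC(=O)C(Br)=C1C | intermediate
10 | 4,4,5,5-tetramethyl-2-(prop-1-en-2-yl)-1,3,2-dioxaborolane | CC(=C)B1OC(C)(C)C(C)(C)O1 | starting material
11 | (S)-4-(2-chloroethyl)-3-methyl-2-(prop-1-en-2-yl)cyclohex-2-en-1-one | ClCC[C@@H]1CCC(=O)C(C(C)=C)=C1C | intermediate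
12 | allyltrimethylsilane | C=CC[Si](C)(C)C | starting material
13 | [1-(trimethylsilyl)prop-2-en-1-yl]lithium | [Li]C(C=C)[Si](C)(C)C | intermediate
14 | (E)-1,3-bis(trimethylsilyl)prop-1-ene | C[Si](C)(C)C/C=C/[Si](C)(C)C | intermediate
15 | (S)-4-(2-chloroethyl)-2-(2-chloropropan-2-yl)-3-methylcyclohex-2-en-1-one | ClCC[C@@H]1CCC(=O)C(C(C)(C)Cl)=C1C | intermediate
16 | (4S)-4-(2-chloroethyl)-3-methyl-2-[2-methyl-3-(trimethylsilyl)pent-4-en-2-yl]cyclohex-2-en-1-one (silyl-bearing centre undefined) | ClCC[C@@H]1CCC(=O)C(C(C)(C)C(C=C)[Si](C)(C)C)=C1C | intermediate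
17 | (4S,4aS,8aR)-4-(2-chloroethyl)-4a,8,8-trimethyl-3,4,4a,5,8,8a-hexahydronaphthalen-1(2H)-one (trans-fused, 4a-methyl cis to the chloroethyl group) | ClCC[C@@H]1CCC(=O)[C@@H]2C(C)(C)C=CC[C@@]12C | intermediate
18 | (4S,4aS,8aR)-4-(2-chloroethyl)-4a,8,8-trimethyloctahydronaphthalen-1(2H)-one | ClCC[C@@H]1CCC(=O)[C@@H]2C(C)(C)CCC[C@@]12C | intermediate
19 | (4R,4aS,8aR)-4-(2-chloroethyl)-4a,8,8-trimethyl-4a,5,6,7,8,8a-hexahydronaphthalen-1(4H)-one | ClCC[C@@H]1C=CC(=O)[C@@H]2C(C)(C)CCC[C@@]12C | intermediate
20 | trimethylsilyl enol ether of the 3-methyl ketone (C-1 oxygen, C-1/C-2 alkene in naphthalenone numbering; 3-methyl trans to the 4-chloroethyl group) | ClCC[C@@H]1[C@@H](C)C=C(O[Si](C)(C)C)[C@@H]2C(C)(C)CCC[C@@]12C | intermediate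
21 | (4R,4aS,8aR)-4-(2-chloroethyl)-3,4a,8,8-tetramethyl-4a,5,6,7,8,8a-hexahydronaphthalen-1(4H)-one | ClCC[C@@H]1C(C)=CC(=O)[C@@H]2C(C)(C)CCC[C@@]12C | intermediate
22 | (4R,4aS,8aR)-4-(2-iodoethyl)-3,4a,8,8-tetramethyl-4a,5,6,7,8,8a-hexahydronaphthalen-1(4H)-one | ICC[C@@H]1C(C)=CC(=O)[C@@H]2C(C)(C)CCC[C@@]12C | intermediate
23 | tert-butyl 4-chloro-3-oxobutanoate | ClCC(=O)CC(=O)OC(C)(C)C | starting material
24 | tert-butyl 4-acetoxy-3-oxobutanoate | CC(=O)OCC(=O)CC(=O)OC(C)(C)C | intermediate
25 | tert-butyl (2E)-4-acetoxy-3-(tosyloxy)but-2-enoate | CC(=O)OC/C(OS(=O)(=O)c1ccc(C)cc1)=C\C(=O)OC(C)(C)C | intermediate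
26 | {2-[(1R,4aR,8aS)-2,5,5,8a-tetramethyl-4-oxo-1,4,4a,5,6,7,8,8a-octahydronaphthalen-1-yl]ethyl}zinc iodide | I[Zn]CC[C@@H]1C(C)=CC(=O)[C@@H]2C(C)(C)CCC[C@@]12C | intermediate
27 | tert-butyl (2Z)-4-acetoxy-3-{2-[(1R,4aR,8aS)-2,5,5,8a-tetramethyl-4-oxo-1,4,4a,5,6,7,8,8a-octahydronaphthalen-1-yl]ethyl}but-2-enoate | CC(=O)OC/C(=C\C(=O)OC(C)(C)C)CC[C@@H]1C(C)=CC(=O)[C@@H]2C(C)(C)CCC[C@@]12C | intermediate
28 | (2Z)-4-acetoxy-3-{2-[(1R,4aR,8aS)-2,5,5,8a-tetramethyl-4-oxo-1,4,4a,5,6,7,8,8a-octahydronaphthalen-1-yl]ethyl}but-2-enoic acid | CC(=O)OC/C(=C\C(=O)O)CC[C@@H]1C(C)=CC(=O)[C@@H]2C(C)(C)CCC[C@@]12C | target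

**Step count and risks**
Total steps: 15. Longest linear sequence: 12 (steps 1–5, 7–11, 14, 15).

Most likely to fail:

1. Step 7 (Proposed new method). The allyl cation may be lost by proton loss (back to the dienone, or towards C-9, which would also erode that stereocentre). The disilylpropene may be protodesilylated by residual HCl. The sequence may stop after the first alkylation, and facial control at C-10 may be incomplete. A reversed order of the two bond formations would only shift the ring A double bond, which step 8 removes. Fallback, known chemistry only: it sets out from 11. Hydrochlorination as before gives chloride 15, which is allylated with allyltrimethylsilane 12 and TiCl4 (established tert-alkyl chloride allylation) to the homoallyl enone F1. Hydroboration of the terminal alkene with 9-BBN and oxidation with NaBO3 gives the primary alcohol F2, and I2, PPh3 and imidazole give the iodide F3. Bu3SnH with AIBN in benzene at 80 °C then closes ring A by 6-endo radical conjugate addition to C-10, anti to the C-9 chain. After acid equilibration at C-5 the saturated ketone 18 is obtained, where the route is rejoined.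

2. Step 14. Zerovalent palladium may ionise the allylic acetate of 25 or 27 instead of inserting into the enol tosylate, and the alkylzinc may be consumed by β-hydride elimination or protonation before transmetalation. Fallback: it sets out from the alkylzinc 26. Acylation with acetoxyacetyl chloride (Pd(PPh3)4 cat., THF) gives the acetoxy ketone F4. Horner–Wadsworth–Emmons olefination with tert-butyl diethylphosphonoacetate (LiCl, DBU, MeCN) then gives 27 together with its (2E) isomer F5, which is removed by chromatography. The route is rejoined at 27.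

3. Step 5. Oxidative addition and transmetalation at the hindered, tetrasubstituted bromo enone may be slow, so that protodeboronation of 10 and reductive debromination of 9 take over. Fallback: it sets out from 9. Ketalisation (ethane-1,2-diol, p-TsOH, benzene, reflux) gives the bromo ketal F6. Bromine–lithium exchange (t-BuLi, THF, −78 °C), addition to acetone and mild hydrolysis with aqueous oxalic acid give the tertiary allylic alcohol F7. Dry HCl in CH2Cl2 converts F7 into the chloride 15, where the route is rejoined inside step 7.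

**Further compounds**
F1 | step 7 | (S)-4-(2-chloroethyl)-3-methyl-2-(2-methylpent-4-en-2-yl)cyclohex-2-en-1-one | ClCC[C@@H]1CCC(=O)C(C(C)(C)CC=C)=C1C
F2 | step 7 | (S)-4-(2-chloroethyl)-2-(5-hydroxy-2-methylpentan-2-yl)-3-methylcyclohex-2-en-1-one | ClCC[C@@H]1CCC(=O)C(C(C)(C)CCCO)=C1C
F3 | step 7 | (S)-4-(2-chloroethyl)-2-(5-iodo-2-methylpentan-2-yl)-3-methylcyclohex-2-en-1-one | ClCC[C@@H]1CCC(=O)C(C(C)(C)CCCI)=C1C
F4 | step 14 | 2-oxo-4-[(1R,4aR,8aS)-2,5,5,8a-tetramethyl-4-oxo-1,4,4a,5,6,7,8,8a-octahydronaphthalen-1-yl]butyl acetate | CC(=O)OCC(=O)CC[C@@H]1C(C)=CC(=O)[C@@H]2C(C)(C)CCC[C@@]12C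
F5 | step 14 | tert-butyl (2E)-4-acetoxy-3-{2-[(1R,4aR,8aS)-2,5,5,8a-tetramethyl-4-oxo-1,4,4a,5,6,7,8,8a-octahydronaphthalen-1-yl]ethyl}but-2-enoate | CC(=O)OC/C(=C/C(=O)OC(C)(C)C)CC[C@@H]1C(C)=CC(=O)[C@@H]2C(C)(C)CCC[C@@]12C
F6 | step 5 | (S)-6-bromo-8-(2-chloroethyl)-7-methyl-1,4-dioxaspiro[4.5]dec-6-ene | ClCC[C@@H]1CCC2(OCCO2)C(Br)=C1C
F7 | step 5 | (S)-4-(2-chloroethyl)-2-(2-hydroxypropan-2-yl)-3-methylcyclohex-2-en-1-one | ClCC[C@@H]1CCC(=O)C(C(C)(C)O)=C1C
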